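The route opens ring C of the apigenin half. Its pyranone consists of C4a, C8a and O1 of a phloroglucinol, one carbonyl carbon (C4), and C3 and C2 of an arylacetylene. A single palladium-catalysed carbonylative annulation therefore unites an ortho-iodophenol, carbon monoxide and 4-benzyloxyphenylacetylene. It forges C4a–C4, C4–C3 and O1–C2 and closes the ring. The precursor is a benzyl-protected 6-aryl-2-iodophenol whose only free hydroxyl lies between the iodinated carbon and the biaryl carbon. Its spectator halide is a chloride rather than a bromide, inert to triphenylphosphine palladium catalysts. Borylation, asymmetric conjugate addition to a ring A chromone (sets C2, S) and hydrogenolysis complete the synthesis.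

Key step: step 4

Assumption: the PyOx catalyst is taken to show on chromones the facial sense established for 3-substituted cyclohexenones, where the (S)-ligand gives (R)-3-aryl ketones, an arrangement that corresponds to a (2R)-flavanone. The (R)-ligand is therefore specified for (2S); if a test with a simple arylboronic acid shows the opposite sense, the commercial antipode is used with no other change.

Remark: the C3′–C8″ biaryl axis carries three oxygen ortho substituents and one hydrogen, is not configurationally stable and is unspecified in the target, so C2 of the flavanone is the only stereogenic element to control.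

Step 1
Reactants: 1 3,5-bis(benzyloxy)phenol
Product: 2 3,5-bis(benzyloxy)-2-iodophenol
Conditions: NIS (1.0 equiv), CH2Cl2, −20 to 0 °C, dark
Reagents that add atoms: N-iodosuccinimide, O=C1CCC(=O)N1I
Why: Electrophilic aromatic iodination of a phloroglucinol diether is fast at low temperature and favours the two equivalent carbons beside the small hydroxyl (to which NIS can hydrogen-bond) over the carbon squeezed between two benzyloxy groups, while one equivalent of NIS holds back di-iodination.

Step 2
Reactants: 2 3,5-bis(benzyloxy)-2-iodophenol; 3 [2-(benzyloxy)-5-chlorophenyl]boronic acid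
Product: 4 3,5-bis(benzyloxy)-2-[2-(benzyloxy)-5-chlorophenyl]phenol
Conditions: Pd(PPh3)4 (5 mol %), K2CO3, DME–H2O, 85 °C
Reagents that add atoms: none
Why: In this Suzuki–Miyaura coupling only the C–I bond can add oxidatively to the triphenylphosphine catalyst, because the electron-rich aryl chloride of 3 is inert, so self-coupling of 3 is excluded, and three small oxygen ortho substituents are tolerated as in related 8-iodoflavone couplings.

Step 3
Reactants: 4 3,5-bis(benzyloxy)-2-[2-(benzyloxy)-5-chlorophenyl]phenol
Product: 5 3,5-bis(benzyloxy)-2-[2-(benzyloxy)-5-chlorophenyl]-6-iodophenol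
Conditions: NIS (1.0 equiv), CH2Cl2, −20 to 0 °C, dark
Reagents that add atoms: N-iodosuccinimide, O=C1CCC(=O)N1I
Why: This second electrophilic aromatic iodination goes to C6 because that carbon lies beside the free hydroxyl and is far less crowded than C4 between two benzyloxy groups, the same ortho-to-hydroxyl preference shown by 2-hydroxy-4,6-dialkoxyphenyl ketones and 5-hydroxyflavones, and the chloroanisole-type ring is too poorly activated to compete.

Step 4
Reactants: 5 3,5-bis(benzyloxy)-2-[2-(benzyloxy)-5-chlorophenyl]-6-iodophenol; 6 1-(benzyloxy)-4-ethynylbenzene; 7 carbon monoxide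
Product: 10 5,7-bis(benzyloxy)-8-[2-(benzyloxy)-5-chlorophenyl]-2-[4-(benzyloxy)phenyl]-4H-chromen-4-one, via ortho-hydroxyaryl ynone 8 (not isolated), via diethylamino enaminone 9 (not isolated)
Conditions: PdCl2(PPh3)2 (5 mol %), 6 (1.5 equiv), CO (10 bar), Et2NH, 100 °C, autoclave
Reagents that add atoms: none
Why: Zerovalent palladium, formed in situ from PdCl2(PPh3)2, inserts into the C–I bond of 5, CO insertion gives the aroylpalladium iodide, and amine-assisted transfer of the acetylide of 6 followed by reductive elimination makes C4a–C4 and C4–C3 in ynone 8. Diethylamine then adds to the β-carbon of the ynone to give enaminone 9, and the neighbouring phenol attacks that same carbon and expels the amine, which forms O1–C2. This is the known carbonylative annulation of 2-iodophenols with terminal arylacetylenes in secondary amines, that is, a carbonylative Sonogashira coupling followed by oxa-Michael addition–elimination. The one ring formed, the pyranone, closes 6-endo-trig on the enaminone, so the 5-exo path from the bare ynone to an aurone is bypassed, and no stereocentre is created. Halide selectivity is secured by the substrate, since an electron-rich aryl chloride does not add oxidatively to a triphenylphosphine palladium catalyst even at this temperature, and CO pressure keeps carbonylation ahead of direct alkynylation to a benzofuran. Regiochemistry is secured because the only free hydroxyl sits between the iodinated carbon and the biaryl carbon, so only the 8-aryl flavone can form.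

Step 5
Reactants: 10 5,7-bis(benzyloxy)-8-[2-(benzyloxy)-5-chlorophenyl]-2-[4-(benzyloxy)phenyl]-4H-chromen-4-one
Product: 11 5,7-bis(benzyloxy)-8-[2-(benzyloxy)-5-(4,4,5,5-tetramethyl-1,3,2-dioxaborolan-2-yl)phenyl]-2-[4-(benzyloxy)phenyl]-4H-chromen-4-one
Conditions: B2pin2, Pd2(dba)3 (2 mol %), XPhos (8 mol %), KOAc, 1,4-dioxane, 100 °C
Reagents that add atoms: bis(pinacolato)diboron, CC1(C)OB(OC1(C)C)B1OC(C)(C)C(C)(C)O1
Why: This is a Miyaura borylation in which the bulky, electron-rich biarylphosphine makes oxidative addition of zerovalent palladium into electron-rich aryl chlorides routine, and the flavone carbonyl and benzyl ethers are indifferent to it.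

Step 6
Reactants: 11 the pinacol boronate of step 5
Product: 12 {4-(benzyloxy)-3-[5,7-bis(benzyloxy)-2-(4-(benzyloxy)phenyl)-4-oxo-4H-chromen-8-yl]phenyl}boronic acid
Conditions: NaIO4, NH4OAc, THF–H2O, rt
Reagents that add atoms: water, O
Why: Oxidative glycol cleavage of the released pinacol by periodate pulls the boronic ester hydrolysis to the free boronic acid, the form that transmetalates under the base-free conditions of step 9, and nothing else in 11 is oxidised by NaIO4.

Step 7
Reactants: 13 1-(2,6-dihydroxy-4-methoxyphenyl)ethanone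
Product: 14 1-[2-(benzyloxy)-6-hydroxy-4-methoxyphenyl]ethanone
Conditions: BnBr (1.05 equiv), K2CO3, acetone, reflux
Reagents that add atoms: benzyl bromide, BrCc1ccccc1
Why: This Williamson etherification stops at the monoether because the two hydroxyls of 13 are equivalent and the one left over is locked in a strong hydrogen bond to the ketone, which lowers its nucleophilicity.

Step 8
Reactants: 14 1-[2-(benzyloxy)-6-hydroxy-4-methoxyphenyl]ethanone
Product: 16 5-(benzyloxy)-7-methoxy-4H-chromen-4-one, via dimethylamino enaminone 15 (not isolated)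
Conditions: DMF-DMA, toluene, 100 °C; then conc. HCl, CH2Cl2, 40 °C
Reagents that add atoms: N,N-dimethylformamide dimethyl acetal, COC(OC)N(C)C
Why: Condensation of the methyl ketone with the formamide acetal gives the E enaminone 15, and acid then triggers 6-endo addition–elimination of the phenol with loss of dimethylamine, the standard enaminone synthesis of 2,3-unsubstituted chromones, which an aryl benzyl ether survives.

Step 9
Reactants: 12 the arylboronic acid of step 6; 16 5-(benzyloxy)-7-methoxy-4H-chromen-4-one
Product: 17 (2S)-penta-O-benzyl precursor, 5,7-bis(benzyloxy)-8-{2-(benzyloxy)-5-[(2S)-5-(benzyloxy)-7-methoxy-4-oxo-3,4-dihydro-2H-chromen-2-yl]phenyl}-2-[4-(benzyloxy)phenyl]-4H-chromen-4-one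
Conditions: Pd(OCOCF3)2 (10 mol %), (R)-4-tert-butyl-2-(pyridin-2-yl)-4,5-dihydro-1,3-oxazole [(R)-t-BuPyOx, 12 mol %], NH4PF6 (30 mol %), H2O (5 equiv), 16 (2 equiv), ClCH2CH2Cl, 60 °C
Reagents that add atoms: none
Why: In this palladium-catalysed asymmetric conjugate addition of an arylboronic acid to a chromone, the cationic divalent palladium–PyOx complex takes up the aryl group of 12 by transmetalation and inserts C2=C3 of 16 in the enantiodetermining step, with the tert-butyl group of the (R)-ligand leaving the Re face of C2 open, which sets (2S); water then protonates the palladium enolate under base-free conditions that cannot racemise the flavanone, and the 2-aryl-substituted enone of the flavone inside 12 is too hindered to act as acceptor.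

Step 10
Reactants: 17 the (2S)-penta-O-benzyl precursor
Product: 18 target, 8-{2-hydroxy-5-[(2S)-5-hydroxy-7-methoxy-4-oxo-3,4-dihydro-2H-chromen-2-yl]phenyl}-5,7-dihydroxy-2-(4-hydroxyphenyl)-4H-chromen-4-one
Conditions: H2 (1 atm), Pd/C (10 wt % Pd), THF–MeOH, rt
Reagents that add atoms: none
Why: Catalytic hydrogenolysis cleaves all five aryl benzyl ethers under neutral conditions at room temperature, where the flavone C2=C3 bond, both ketones and the benzylic C2–O1 bond are expected to persist and the base-sensitive C2 stereocentre cannot scramble through ring opening to the chalcone.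

Compound list
1 | 3,5-bis(benzyloxy)phenol | Oc1cc(OCc2ccccc2)cc(OCc2ccccc2)c1 | starting material
2 | 3,5-bis(benzyloxy)-2-iodophenol | Oc1cc(OCc2ccccc2)cc(OCc2ccccc2)c1I | intermediate
3 | [2-(benzyloxy)-5-chlorophenyl]boronic acid | OB(O)c1cc(Cl)ccc1OCc1ccccc1 | starting material
4 | 3,5-bis(benzyloxy)-2-[2-(benzyloxy)-5-chlorophenyl]phenol | Oc1cc(OCc2ccccc2)cc(OCc2ccccc2)c1-c1cc(Cl)ccc1OCc1ccccc1 | intermediate
5 | 3,5-bis(benzyloxy)-2-[2-(benzyloxy)-5-chlorophenyl]-6-iodophenol | Oc1c(I)c(OCc2ccccc2)cc(OCc2ccccc2)c1-c1cc(Cl)ccc1OCc1ccccc1 | intermediate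
6 | 1-(benzyloxy)-4-ethynylbenzene | C#Cc1ccc(OCc2ccccc2)cc1 | starting material
7 | carbon monoxide | [C-]#[O+] | starting material
8 | 1-{4,6-bis(benzyloxy)-3-[2-(benzyloxy)-5-chlorophenyl]-2-hydroxyphenyl}-3-[4-(benzyloxy)phenyl]prop-2-yn-1-one | O=C(C#Cc1ccc(OCc2ccccc2)cc1)c1c(O)c(-c2cc(Cl)ccc2OCc2ccccc2)c(OCc2ccccc2)cc1OCc1ccccc1 | intermediate
9 | (E)-1-{4,6-bis(benzyloxy)-3-[2-(benzyloxy)-5-chlorophenyl]-2-hydroxyphenyl}-3-[4-(benzyloxy)phenyl]-3-(diethylamino)prop-2-en-1-one (drawn as the E isomer) | CCN(CC)/C(=C/C(=O)c1c(O)c(-c2cc(Cl)ccc2OCc2ccccc2)c(OCc2ccccc2)cc1OCc1ccccc1)c1ccc(OCc2ccccc2)cc1 | intermediate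
10 | 5,7-bis(benzyloxy)-8-[2-(benzyloxy)-5-chlorophenyl]-2-[4-(benzyloxy)phenyl]-4H-chromen-4-one | O=c1cc(-c2ccc(OCc3ccccc3)cc2)oc2c(-c3cc(Cl)ccc3OCc3ccccc3)c(OCc3ccccc3)cc(OCc3ccccc3)c12 | intermediate
11 | pinacol boronate of 10 (Bpin in place of Cl) | O=c1cc(-c2ccc(OCc3ccccc3)cc2)oc2c(-c3cc(B4OC(C)(C)C(C)(C)O4)ccc3OCc3ccccc3)c(OCc3ccccc3)cc(OCc3ccccc3)c12 | intermediate
12 | boronic acid corresponding to 11 | O=c1cc(-c2ccc(OCc3ccccc3)cc2)oc2c(-c3cc(B(O)O)ccc3OCc3ccccc3)c(OCc3ccccc3)cc(OCc3ccccc3)c12 | intermediate
13 | 1-(2,6-dihydroxy-4-methoxyphenyl)ethanone | CC(=O)c1c(O)cc(OC)cc1O | starting material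
14 | 1-[2-(benzyloxy)-6-hydroxy-4-methoxyphenyl]ethanone | CC(=O)c1c(O)cc(OC)cc1OCc1ccccc1 | intermediate
15 | (E)-1-[2-(benzyloxy)-6-hydroxy-4-methoxyphenyl]-3-(dimethylamino)prop-2-en-1-one | CN(C)/C=C/C(=O)c1c(O)cc(OC)cc1OCc1ccccc1 | intermediate
16 | 5-(benzyloxy)-7-methoxy-4H-chromen-4-one | COc1cc(OCc2ccccc2)c2c(=O)ccoc2c1 | intermediate
17 | (2S)-penta-O-benzyl flavanone–flavone | COc1cc(OCc2ccccc2)c2c(c1)O[C@H](c1ccc(OCc3ccccc3)c(-c3c(OCc4ccccc4)cc(OCc4ccccc4)c4c(=O)cc(-c5ccc(OCc6ccccc6)cc5)oc34)c1)CC2=O | intermediate
18 | (2S)-2,3-dihydro-7-O-methylamentoflavone (CNP0107492.1) | COc1cc(O)c2c(c1)O[C@H](c1ccc(O)c(-c3c(O)cc(O)c4c(=O)cc(-c5ccc(O)cc5)oc34)c1)CC2=O | target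

Total step count: 10. Longest linear sequence: 8 steps (steps 1, 2, 3, 4, 5, 6, 9, 10); steps 7 and 8 form the side branch.

Steps most likely to fail

**Step 4.**
- Risk: oxidative addition into the electron-rich, doubly flanked C–I bond may be slow under CO. Diethylamine may intercept the aroylpalladium species (aminocarbonylation). Alkynylation may also outrun CO insertion and end in benzofuran closure.
- Fallback: it sets out from 5 and 6 and rejoins the route at 8, hence at 10. It brings the carbonyl carbon in already attached to the alkyne.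
- Alkyne 6 is deprotonated with n-BuLi (THF, −78 °C) and acylated with N-methoxy-N-methylcarbamoyl chloride. This gives the Weinreb amide N-methoxy-N-methyl-3-[4-(benzyloxy)phenyl]prop-2-ynamide F1.
- Iodophenol 5 is treated with n-BuLi (2.2 equiv, THF, −78 °C). O–H deprotonation is followed by iodine–lithium exchange, which leaves the chloride untouched, to give the lithium 2-lithiophenoxide F2.
- F2 is acylated by F1, and an acidic quench releases ynone 8, now isolated. Warming 8 with Et2NH in EtOH carries it through 9 to flavone 10.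

**Step 9.**
- Risk: insertion into the electron-rich 5,7-dioxygenated chromone may be sluggish, so protodeboronation of the para-alkoxyarylboronic acid takes over. Facial discrimination may also be eroded for such an electron-rich aryl group.
- Fallback: it sets out from 10 and 14 and rejoins at 17. It builds the flavanone from a chalcone and secures the configuration by resolution.
- Chloride 10 is vinylated with potassium vinyltrifluoroborate, CH2=CHBF3K (Pd(OAc)2, XPhos, K2CO3, THF–H2O, 85 °C), to give the 5-vinyl analogue of 10, styrene F3.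
- Lemieux–Johnson cleavage (catalytic OsO4, NaIO4, 2,6-lutidine, dioxane–H2O) gives the 5-formyl analogue of 10, aldehyde F4.
- Claisen–Schmidt condensation of F4 with 14 (Ba(OH)2·8H2O, MeOH–THF, 40 °C) gives the (E)-2′-hydroxychalcone F5.
- NaOAc in refluxing EtOH closes F5 by oxa-Michael addition to the racemic penta-O-benzyl flavanone F6.
- Preparative HPLC on a cellulose carbamate chiral phase delivers 17. The (2R)-enantiomer F7 is re-equilibrated to F6 with NaOAc and recycled.

**Step 2.**
- Risk: oxidative addition into the electron-rich, doubly ortho-flanked iodophenoxide may be slower than protodeboronation of 3 and reductive loss of iodine.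
- Fallback: it sets out from 1 and 3, rejoins at 4 and bypasses 2. It forms the biaryl bond by ligand coupling (Pinhey arylation) instead of cross-coupling.
- Boronic acid 3 is converted with Pb(OAc)4 and catalytic Hg(OAc)2 (CHCl3, 40 °C) into [2-(benzyloxy)-5-chlorophenyl]lead triacetate F8.
- In CHCl3–pyridine, F8 binds phenol 1 through oxygen and transfers its aryl group only to an ortho carbon, giving 4. A slight excess of 1 limits double arylation.

Further compounds
F1 | step 4 | N-methoxy-N-methyl-3-[4-(benzyloxy)phenyl]prop-2-ynamide | CON(C)C(=O)C#Cc1ccc(OCc2ccccc2)cc1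
F2 | step 4 | lithium 2-lithiophenoxide derived from 5 | [Li]Oc1c([Li])c(OCc2ccccc2)cc(OCc2ccccc2)c1-c1cc(Cl)ccc1OCc1ccccc1
F3 | step 9 | 5,7-bis(benzyloxy)-8-[2-(benzyloxy)-5-vinylphenyl]-2-[4-(benzyloxy)phenyl]-4H-chromen-4-one | C=Cc1ccc(OCc2ccccc2)c(-c2c(OCc3ccccc3)cc(OCc3ccccc3)c3c(=O)cc(-c4ccc(OCc5ccccc5)cc4)oc23)c1
F4 | step 9 | 4-(benzyloxy)-3-{5,7-bis(benzyloxy)-2-[4-(benzyloxy)phenyl]-4-oxo-4H-chromen-8-yl}benzaldehyde | O=Cc1ccc(OCc2ccccc2)c(-c2c(OCc3ccccc3)cc(OCc3ccccc3)c3c(=O)cc(-c4ccc(OCc5ccccc5)cc4)oc23)c1
F5 | step 9 | (E)-chalcone from F4 and 14 | COc1cc(O)c(C(=O)/C=C/c2ccc(OCc3ccccc3)c(-c3c(OCc4ccccc4)cc(OCc4ccccc4)c4c(=O)cc(-c5ccc(OCc6ccccc6)cc5)oc34)c2)c(OCc2ccccc2)c1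
F6 | step 9 | racemic penta-O-benzyl flavanone–flavone | COc1cc(OCc2ccccc2)c2c(c1)OC(c1ccc(OCc3ccccc3)c(-c3c(OCc4ccccc4)cc(OCc4ccccc4)c4c(=O)cc(-c5ccc(OCc6ccccc6)cc5)oc34)c1)CC2=O
F7 | step 9 | (2R)-penta-O-benzyl flavanone–flavone | COc1cc(OCc2ccccc2)c2c(c1)O[C@@H](c1ccc(OCc3ccccc3)c(-c3c(OCc4ccccc4)cc(OCc4ccccc4)c4c(=O)cc(-c5ccc(OCc6ccccc6)cc5)oc34)c1)CC2=O
F8 | step 2 | [2-(benzyloxy)-5-chlorophenyl]lead triacetate | CC(=O)O[Pb](OC(C)=O)(OC(C)=O)c1cc(Cl)ccc1OCc1ccccc1
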